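**Plan**
Retrosynthetic cuts, in order: the enone Cα=Cβ bond (Claisen–Schmidt), the ring A C1'–acyl bond (ortho-lithiation/acylation), C6''=C7'' (Wittig), ring A C3'–C1'' (Negishi) and last C3''–O (C–H oxidation). This leads back to (S)-citronellyl bromide, 2-iodoresorcinol and 4-hydroxybenzaldehyde.
Enabling feature: the carbinol carbon C3'' (methyl, arylethyl arm C1''–C2'', homoprenyl arm C4''–C8'') is a citronellane methine. Its oxygen is 1,4 to C6'', so with C6'' as a carboxyl group the atoms O, C3'', C4'', C5'', C6'' form a gamma-lactone ring.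
Forward order: the terpene is trimmed to the C6'' acid, and the lactone (the only ring built, reopened later) is closed by C–H oxidation. Its bromoethyl arm is joined to ring A, the lactone is reduced and olefinated back to the homoprenyl arm, ring A is acetylated, ring B is added by aldol condensation, and the protecting groups are removed.
Stereochemistry: C3'' is the only stereocentre. It is the C3 methine of (S)-citronellyl bromide, where H is replaced by O with retention. The enone is E by thermodynamic control.

Key step: step 3

Remark: ring A is the acyl-bearing ring (C1'–C6'), ring B the 4-hydroxyphenyl ring, and the side chain on C3' is C1''–C8''. The CIP label at C3'' changes with arm priorities (S in 10–12, R elsewhere) while the spatial arrangement set in step 3 is never touched.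

**Step 1**
Reactants: 1 (S)-citronellyl bromide [(6S)-8-bromo-2,6-dimethyloct-2-ene]
Product: 3 (4S)-6-bromo-4-methylhexanal, via ozonide 2 (not isolated)
Conditions: O3, CH2Cl2, −78 °C; then PPh3, −78 → 25 °C
Reagents that add atoms: ozone, [O-][O+]=O
Why: Ozonolysis cleaves the only C=C bond by way of ozonide 2 and the phosphine reduces the peroxide to release the C6'' aldehyde and acetone, while the primary bromide and the remote methine stereocentre are not affected.

**Step 2**
Reactants: 3 (4S)-6-bromo-4-methylhexanal
Product: 4 (4S)-6-bromo-4-methylhexanoic acid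
Conditions: NaClO2, NaH2PO4, 2-methyl-2-butene, t-BuOH/H2O, 0 → 25 °C
Reagents that add atoms: sodium chlorite, [Na+].[O-]Cl=O
Why: Pinnick oxidation, in which chlorous acid adds to the formyl group and fragments to the acid and HOCl (trapped by 2-methyl-2-butene), is specific for aldehydes and cannot epimerise a stereocentre that is gamma to the carbonyl group.

**Step 3**
Reactants: 4 (4S)-6-bromo-4-methylhexanoic acid
Product: 6 (5R)-5-(2-bromoethyl)-5-methyloxolan-2-one, via hydroxy acid 5 (not isolated)
Conditions: [Fe((S,S)-PDP)(CH3CN)2](SbF6)2 (3 × 5 mol%), H2O2 (50% aq., 3 × 1.2 equiv, slow addition), CH3CN, 25 °C, no added acetic acid; PDP = N,N'-bis(2-pyridylmethyl)-2,2'-bipyrrolidine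
Reagents that add atoms: hydrogen peroxide, OO
Why: The acid itself serves as the carboxylate ligand of the divalent iron complex, H2O2 turns this into a formally pentavalent iron–oxo carboxylate, and the oxo group removes the hydrogen atom of the methine three carbons away through a cyclic transition state, after which hydroxyl rebound gives hydroxy acid 5. The closest known reaction type is the carboxylate-directed gamma-lactonisation of tertiary C–H bonds with non-heme iron/H2O2 catalysts, whose metal-free relative is dioxirane O-insertion. The single ring is closed by 5-exo-trig attack of the new tertiary hydroxyl on the carboxyl carbon with loss of water, which should be spontaneous for a gamma-hydroxy acid with a fully substituted carbinol carbon. The new oxygen-bearing stereocentre is governed by the substrate alone: rebound is faster than inversion of the caged tertiary radical, so O takes the place of H with retention, the (S) methine becomes the (R) carbinol, and either antipode of the catalyst should lead to the same lactone. The step needs site selectivity, chemoselectivity and stereoretention; the substrate offers one tertiary C–H only, placed where the bound carboxylate can reach it, all CH2 groups are inductively deactivated by CO2H or Br, no alkene or arene is present yet, and the electron-poor lactone has no tertiary C–H left to be oxidised further.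

**Step 4**
Reactants: 7 2-iodoresorcinol (2-iodobenzene-1,3-diol)
Product: 8 2-iodo-1,3-bis(methoxymethoxy)benzene
Conditions: MeOCH2Cl, i-Pr2NEt, CH2Cl2, 0 → 25 °C
Reagents that add atoms: chloromethyl methyl ether, COCCl
Why: O-Alkylation of both phenols (Williamson-type substitution on the highly electrophilic alpha-chloro ether under amine base) should give the bis-acetal, which tolerates organometallic reagents and later directs ring lithiation.

**Step 5**
Reactants: 6 (5R)-5-(2-bromoethyl)-5-methyloxolan-2-one; 8 2-iodo-1,3-bis(methoxymethoxy)benzene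
Product: 10 (5S)-5-{2-[2,6-bis(methoxymethoxy)phenyl]ethyl}-5-methyloxolan-2-one, via alkylzinc bromide 9 (not isolated)
Conditions: Zn dust (activated with BrCH2CH2Br, Me3SiCl), LiCl, THF, 50 °C; then 8, Pd(OAc)2 (2 mol%), SPhos (4 mol%), THF, 50 °C
Reagents that add atoms: none
Why: Insertion of LiCl-activated zinc into the primary C–Br bond gives a lactone-tolerant alkylzinc, and Negishi coupling (oxidative addition of the aryl iodide to zerovalent palladium, transmetalation, reductive elimination) with the bulky biarylphosphine SPhos (2-dicyclohexylphosphino-2',6'-dimethoxybiphenyl) should forge C3'–C1'' at the doubly ortho-substituted carbon faster than beta-hydride elimination, the quaternary stereocentre being a bystander.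

**Step 6**
Reactants: 10 (5S)-5-{2-[2,6-bis(methoxymethoxy)phenyl]ethyl}-5-methyloxolan-2-one
Product: 11 (5S)-5-{2-[2,6-bis(methoxymethoxy)phenyl]ethyl}-5-methyloxolan-2-ol (lactol; both anomers)
Conditions: i-Bu2AlH (1.1 equiv), CH2Cl2, −78 °C; aq. potassium sodium tartrate
Reagents that add atoms: none
Why: Partial reduction of a lactone with i-Bu2AlH at −78 °C stops at the tetrahedral aluminium hemiacetal, which gives the lactol on work-up, and the aryl acetals are inert to the hydride.

**Step 7**
Reactants: 11 (5S)-5-{2-[2,6-bis(methoxymethoxy)phenyl]ethyl}-5-methyloxolan-2-ol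
Product: 13 (3R)-1-[2,6-bis(methoxymethoxy)phenyl]-3,7-dimethyloct-6-en-3-ol, via open-chain hydroxy aldehyde 12 (not isolated)
Conditions: i-PrPPh3I, n-BuLi, THF, 0 °C; then 11, 0 → 25 °C
Reagents that add atoms: isopropyltriphenylphosphonium iodide, CC(C)[P+](c1ccccc1)(c1ccccc1)c1ccccc1.[I-]
Why: In a Wittig olefination the lactol equilibrates under excess base with its open hydroxy aldehyde, which the non-stabilised isopropylidene ylide traps to rebuild the C6''=C7'' bond (no E/Z question for a dimethyl terminus) and to unveil the tertiary alcohol.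

**Step 8**
Reactants: 13 (3R)-1-[2,6-bis(methoxymethoxy)phenyl]-3,7-dimethyloct-6-en-3-ol
Product: 14 {[(3R)-1-[2,6-bis(methoxymethoxy)phenyl]-3,7-dimethyloct-6-en-3-yl]oxy}triethylsilane
Conditions: Et3SiOTf, 2,6-lutidine, CH2Cl2, −78 → 0 °C
Reagents that add atoms: triethylsilyl trifluoromethanesulfonate, CC[Si](CC)(CC)OS(=O)(=O)C(F)(F)F
Why: Silylation with a silyl triflate and a hindered pyridine base is the standard way to cap a tertiary alcohol, the aryl acetals should survive because the base is non-nucleophilic and the temperature low, and the ether removes the acidic O–H before the lithiation.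

**Step 9**
Reactants: 14 {[(3R)-1-[2,6-bis(methoxymethoxy)phenyl]-3,7-dimethyloct-6-en-3-yl]oxy}triethylsilane
Product: 16 1-{3-[(3R)-3,7-dimethyl-3-(triethylsilyloxy)oct-6-en-1-yl]-2,4-bis(methoxymethoxy)phenyl}ethan-1-one, via aryllithium 15 (not isolated)
Conditions: n-BuLi, TMEDA, THF, 0 °C; then MeC(O)N(OMe)Me, −78 → 0 °C; H2O
Reagents that add atoms: N-methoxy-N-methylacetamide, CC(=O)N(C)OC
Why: In a directed ortho-metalation each methoxymethoxy group binds n-BuLi and acidifies its free ortho C–H (the two such positions are equivalent by symmetry), and the aryllithium adds to the N-methoxy-N-methyl amide to give a chelated tetrahedral adduct that releases the methyl ketone only on work-up (Weinreb ketone synthesis), which rules out over-addition.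

**Step 10**
Reactants: 17 4-hydroxybenzaldehyde
Product: 18 4-(methoxymethoxy)benzaldehyde
Conditions: MeOCH2Cl, i-Pr2NEt, CH2Cl2, 0 → 25 °C
Reagents that add atoms: chloromethyl methyl ether, COCCl
Why: The same Williamson-type O-alkylation masks the phenol, whose phenoxide would otherwise deactivate the aldehyde toward enolate addition in the next step.

**Step 11**
Reactants: 16 1-{3-[(3R)-3,7-dimethyl-3-(triethylsilyloxy)oct-6-en-1-yl]-2,4-bis(methoxymethoxy)phenyl}ethan-1-one; 18 4-(methoxymethoxy)benzaldehyde
Product: 20 (2E)-1-{3-[(3R)-3,7-dimethyl-3-(triethylsilyloxy)oct-6-en-1-yl]-2,4-bis(methoxymethoxy)phenyl}-3-[4-(methoxymethoxy)phenyl]prop-2-en-1-one, via aldol adduct 19 (not isolated)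
Conditions: KOH, EtOH/H2O, 25 °C
Reagents that add atoms: none
Why: In a Claisen–Schmidt condensation the methyl ketone enolate adds to the non-enolisable aldehyde and the aldol loses water by an E1cB path to the conjugated enone, whose E geometry is the thermodynamic one, while acetals and the hindered silyl ether are stable to hydroxide.

**Step 12**
Reactants: 20 (2E)-1-{3-[(3R)-3,7-dimethyl-3-(triethylsilyloxy)oct-6-en-1-yl]-2,4-bis(methoxymethoxy)phenyl}-3-[4-(methoxymethoxy)phenyl]prop-2-en-1-one
Product: 21 (2E)-1-{2,4-dihydroxy-3-[(3R)-3-hydroxy-3,7-dimethyloct-6-en-1-yl]phenyl}-3-(4-hydroxyphenyl)prop-2-en-1-one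
Conditions: HCl (3 M aq.), MeOH, 25 °C
Reagents that add atoms: none
Why: Acid-catalysed acetal solvolysis (transfer of the methoxymethyl groups to methanol through oxocarbenium ions) and protodesilylation remove all four protecting groups under the mild conditions customary for methoxymethyl-protected prenyl and geranyl chalcones, the saturated tertiary alcohol being neither allylic nor benzylic and therefore slow to ionise in dilute acid at room temperature.

**Compound list**
1 | (S)-citronellyl bromide [(6S)-8-bromo-2,6-dimethyloct-2-ene] | CC(C)=CCC[C@H](C)CCBr | starting material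
2 | 3-[(3S)-5-bromo-3-methylpentyl]-5,5-dimethyl-1,2,4-trioxolane (ozonide; both epimers at the ring CH) | CC1(C)OOC(CC[C@H](C)CCBr)O1 | intermediate (not isolated)
3 | (4S)-6-bromo-4-methylhexanal | O=CCC[C@H](C)CCBr | intermediate
4 | (4S)-6-bromo-4-methylhexanoic acid | OC(=O)CC[C@H](C)CCBr | intermediate
5 | (4R)-6-bromo-4-hydroxy-4-methylhexanoic acid | OC(=O)CC[C@@](C)(O)CCBr | intermediate (not isolated)
6 | (5R)-5-(2-bromoethyl)-5-methyloxolan-2-one | O=C1CC[C@@](C)(O1)CCBr | intermediate
7 | 2-iodoresorcinol (2-iodobenzene-1,3-diol) | Oc1cccc(O)c1I | starting material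
8 | 2-iodo-1,3-bis(methoxymethoxy)benzene | COCOc1cccc(OCOC)c1I | intermediate
9 | bromo{2-[(2R)-2-methyl-5-oxooxolan-2-yl]ethyl}zinc | O=C1CC[C@@](C)(O1)CC[Zn]Br | intermediate (not isolated)
10 | (5S)-5-{2-[2,6-bis(methoxymethoxy)phenyl]ethyl}-5-methyloxolan-2-one | O=C1CC[C@@](C)(O1)CCc1c(OCOC)cccc1OCOC | intermediate
11 | (5S)-5-{2-[2,6-bis(methoxymethoxy)phenyl]ethyl}-5-methyloxolan-2-ol (lactol; both anomers) | OC1CC[C@@](C)(O1)CCc1c(OCOC)cccc1OCOC | intermediate
12 | (4S)-6-[2,6-bis(methoxymethoxy)phenyl]-4-hydroxy-4-methylhexanal | O=CCC[C@@](C)(O)CCc1c(OCOC)cccc1OCOC | intermediate (not isolated)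
13 | (3R)-1-[2,6-bis(methoxymethoxy)phenyl]-3,7-dimethyloct-6-en-3-ol | CC(C)=CCC[C@@](C)(O)CCc1c(OCOC)cccc1OCOC | intermediate
14 | {[(3R)-1-[2,6-bis(methoxymethoxy)phenyl]-3,7-dimethyloct-6-en-3-yl]oxy}triethylsilane | CC(C)=CCC[C@@](C)(O[Si](CC)(CC)CC)CCc1c(OCOC)cccc1OCOC | intermediate
15 | {3-[(3R)-3,7-dimethyl-3-(triethylsilyloxy)oct-6-en-1-yl]-2,4-bis(methoxymethoxy)phenyl}lithium | CC(C)=CCC[C@@](C)(O[Si](CC)(CC)CC)CCc1c(OCOC)ccc([Li])c1OCOC | intermediate (not isolated)
16 | 1-{3-[(3R)-3,7-dimethyl-3-(triethylsilyloxy)oct-6-en-1-yl]-2,4-bis(methoxymethoxy)phenyl}ethan-1-one | CC(C)=CCC[C@@](C)(O[Si](CC)(CC)CC)CCc1c(OCOC)ccc(C(C)=O)c1OCOC | intermediate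
17 | 4-hydroxybenzaldehyde | O=Cc1ccc(O)cc1 | starting material
18 | 4-(methoxymethoxy)benzaldehyde | O=Cc1ccc(OCOC)cc1 | intermediate
19 | 1-{3-[(3R)-3,7-dimethyl-3-(triethylsilyloxy)oct-6-en-1-yl]-2,4-bis(methoxymethoxy)phenyl}-3-hydroxy-3-[4-(methoxymethoxy)phenyl]propan-1-one (aldol; both epimers at the new carbinol carbon) | CC(C)=CCC[C@@](C)(O[Si](CC)(CC)CC)CCc1c(OCOC)ccc(C(=O)CC(O)c2ccc(OCOC)cc2)c1OCOC | intermediate (not isolated)
20 | (2E)-1-{3-[(3R)-3,7-dimethyl-3-(triethylsilyloxy)oct-6-en-1-yl]-2,4-bis(methoxymethoxy)phenyl}-3-[4-(methoxymethoxy)phenyl]prop-2-en-1-one | CC(C)=CCC[C@@](C)(O[Si](CC)(CC)CC)CCc1c(OCOC)ccc(C(=O)/C=C/c2ccc(OCOC)cc2)c1OCOC | intermediate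
21 | (2E)-1-{2,4-dihydroxy-3-[(3R)-3-hydroxy-3,7-dimethyloct-6-en-1-yl]phenyl}-3-(4-hydroxyphenyl)prop-2-en-1-one | CC(C)=CCC[C@@](C)(O)CCc1c(O)ccc(C(=O)/C=C/c2ccc(O)cc2)c1O | target

**Step count and risks**
Total step count: 12. Longest linear sequence: 10 steps (steps 1, 2, 3, 5, 6, 7, 8, 9, 11 and 12, from 1).

Steps most likely to fail:

1. Step 3. Hydrogen abstraction at a methine that is inductively deactivated from both sides (carboxyl and bromide) may be slow. The catalyst would then decay before conversion is complete, and methylene oxidation would begin to compete. The fallback takes the carbinol from the chiral pool instead of making it by C–H oxidation. (R)-Linalool F1 would be silylated (Et3SiOTf, 2,6-lutidine) to its triethylsilyl ether F2. Hydroboration of the vinyl group alone with 9-borabicyclo[3.3.1]nonane would give the B-alkyl borane F3. A Suzuki–Miyaura coupling (PdCl2(dppf), K3PO4, THF/H2O, 60 °C; dppf = 1,1'-bis(diphenylphosphino)ferrocene) with aryl iodide 8 would complete the sequence. The fallback sets out from 8 and comes back to the route at silyl ether 14, so steps 9, 11 and 12 follow unchanged.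

2. Step 12. Acid-catalysed addition of methanol or of the C3'' hydroxyl to the C6''=C7'' bond, or ionisation at C3'' with capture by a ring A phenol oxygen, may outrun cleavage of the two less labile aryl acetals. The fallback replaces Brønsted acid by silyl transfer under buffered aprotic conditions followed by fluoride. Setting out from 20, Me3SiOTf and 2,2'-bipyridyl in CH3CN (0 → 25 °C) would move each methoxymethyl group to a pyridine nitrogen and leave the tris(trimethylsilyl) ether F6. Its four silyl groups would then be removed with Bu4NF buffered by AcOH in THF at 0 °C, arriving at 21.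

3. Step 5. Zinc insertion may stay incomplete or the alkylzinc may be protonated, and transmetalation to the doubly ortho-substituted arylpalladium iodide may be slow enough for reduction of the aryl iodide to take over. The fallback reverses the polarity of the partners. Setting out from 8, iodine–magnesium exchange (i-PrMgCl·LiCl, THF, −20 °C) would give the arylmagnesium chloride F4, and ZnCl2 would turn it into the arylzinc chloride F5. This nucleophile would be coupled with alkyl bromide 6 as the electrophile (Pd2(dba)3, tricyclopentylphosphine, N-methylimidazole, THF/N-methylpyrrolidone, 80 °C; dba = dibenzylideneacetone), coming back to the route at 10.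

**Further compounds**
F1 | step 3 | (R)-linalool [(3R)-3,7-dimethylocta-1,6-dien-3-ol] | CC(C)=CCC[C@@](C)(O)C=C
F2 | step 3 | triethyl{[(3R)-3,7-dimethylocta-1,6-dien-3-yl]oxy}silane | CC(C)=CCC[C@@](C)(O[Si](CC)(CC)CC)C=C
F3 | step 3 | 9-[(3S)-3,7-dimethyl-3-(triethylsilyloxy)oct-6-en-1-yl]-9-borabicyclo[3.3.1]nonane | CC(C)=CCC[C@@](C)(O[Si](CC)(CC)CC)CCB1C2CCCC1CCC2
F4 | step 5 | [2,6-bis(methoxymethoxy)phenyl]magnesium chloride | COCOc1cccc(OCOC)c1[Mg]Cl
F5 | step 5 | [2,6-bis(methoxymethoxy)phenyl]zinc chloride | COCOc1cccc(OCOC)c1[Zn]Cl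
F6 | step 12 | (2E)-1-{3-[(3R)-3,7-dimethyl-3-(triethylsilyloxy)oct-6-en-1-yl]-2,4-bis(trimethylsilyloxy)phenyl}-3-[4-(trimethylsilyloxy)phenyl]prop-2-en-1-one | CC(C)=CCC[C@@](C)(O[Si](CC)(CC)CC)CCc1c(O[Si](C)(C)C)ccc(C(=O)/C=C/c2ccc(O[Si](C)(C)C)cc2)c1O[Si](C)(C)C
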